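**Retrosynthetic overview**

- Numbering: ring A is O1, C2(=O), C3(Me), C4(O-palmitoyl), C5; the side chain is C1'–C13', with C13' on furan ring B. The strategy rests on the exocyclic C5=C1' alkene of ring A beside the C2' methyl stereocentre: both sp2 carbons are kept as vicinal sp3 stereocentres (C5–H, C1'–O) until late, and their anti relation is converted into the E geometry by anti-elimination.
- Disconnections: the O4–acyl ester; C5=C1' back to the (5S,1'S) C1' carbinol; ring A at C4–C5 and O1–C2 (β-lithiated MOM-acrylate plus α-silyloxy aldehyde, addition then lactonisation).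
- Aldehyde: C1'–O and C2'–Me come from Sharpless epoxidation and Me3Al opening of an E-allylic alcohol. The chain comes from 8-bromogeranyl acetate by two copper-catalysed Grignard couplings (C4'–C5' and C12'–C13') and an acetylide hydroxymethylation (C5–C1').
- Ring order: furan ring B is bought (furan-3-ylmethanol); ring A is the only ring made, in the key step.

Key step: step 17

Remark: read from the target SMILES, the exocyclic alkene is E (C2' cis to C4) and C2' is S; the but-3-ynyl unit is bought as (4-bromobut-1-yn-1-yl)trimethylsilane, and the C3 unit of ring A comes from methyl propanoate.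

**Route**

Step 1
Reactants: 1 geranyl acetate
Product: 2 (2E,6E)-8-hydroxy-3,7-dimethylocta-2,6-dien-1-yl acetate
Conditions: SeO2 (cat.), t-BuOOH, CH2Cl2, 0 °C → rt
Reagents that add atoms: tert-butyl hydroperoxide, CC(C)(C)OO (oxygen relayed through catalytic SeO2, O=[Se]=O)
Why: SeO2-catalysed allylic oxidation (ene reaction then [2,3]-shift) should hydroxylate the E-methyl group of the electron-rich terminal alkene, the C2=C3 alkene being deactivated by its allylic acetate.

Step 2
Reactants: 2 (2E,6E)-8-hydroxy-3,7-dimethylocta-2,6-dien-1-yl acetate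
Product: 3 (2E,6E)-8-bromo-3,7-dimethylocta-2,6-dien-1-yl acetate
Conditions: CBr4, PPh3, CH2Cl2, 0 °C
Reagents that add atoms: carbon tetrabromide, BrC(Br)(Br)Br
Why: Appel bromination of a primary allylic alcohol proceeds by SN2 without allylic transposition and leaves the acetate alone.

Step 3
Reactants: 3 (2E,6E)-8-bromo-3,7-dimethylocta-2,6-dien-1-yl acetate; 4 (4-bromobut-1-yn-1-yl)trimethylsilane
Product: 6 (2E,6E)-3,7-dimethyl-12-(trimethylsilyl)dodeca-2,6-dien-11-yn-1-yl acetate, via butynyl Grignard reagent 5 (not isolated)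
Conditions: 4, Mg, THF, rt; then 3, Li2CuCl4 (cat.), THF, −78 → −20 °C
Reagents that add atoms: none
Why: Copper-catalysed Grignard cross-coupling should substitute the primary allylic bromide at its CH2 carbon with retention of the E alkene, the bromide reacting far faster than the acetate at low temperature (any acetate lost would only anticipate step 4).

Step 4
Reactants: 6 (2E,6E)-3,7-dimethyl-12-(trimethylsilyl)dodeca-2,6-dien-11-yn-1-yl acetate
Product: 7 (2E,6E)-3,7-dimethyl-12-(trimethylsilyl)dodeca-2,6-dien-11-yn-1-ol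
Conditions: i-Bu2AlH, CH2Cl2, −78 °C; aq. potassium sodium tartrate
Reagents that add atoms: none
Why: Reductive ester cleavage with i-Bu2AlH at −78 °C frees the allylic alcohol without touching the C-silyl alkyne, which basic methanolysis would also cleave.

Step 5
Reactants: 7 (2E,6E)-3,7-dimethyl-12-(trimethylsilyl)dodeca-2,6-dien-11-yn-1-ol
Product: 9 [(6E,10E)-12-chloro-6,10-dimethyldodeca-6,10-dien-1-yn-1-yl]trimethylsilane, via allylic mesylate 8 (not isolated)
Conditions: MsCl, LiCl, 2,4,6-collidine, DMF, 0 °C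
Reagents that add atoms: lithium chloride, [Li+].[Cl-]; methanesulfonyl chloride, CS(=O)(=O)Cl (its mesyl group is carried by 8 and its chloride joins the chloride pool)
Why: Mesylation followed by in situ SN2 displacement with chloride converts a primary allylic alcohol into the chloride without allylic rearrangement or loss of E geometry.

Step 6
Reactants: 10 furan-3-ylmethanol
Product: 12 3-(chloromethyl)furan, via furylmethyl mesylate 11 (not isolated)
Conditions: MsCl, LiCl, 2,4,6-collidine, DMF, 0 °C; used at once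
Reagents that add atoms: lithium chloride, [Li+].[Cl-]; methanesulfonyl chloride, CS(=O)(=O)Cl (its mesyl group is carried by 11 and its chloride joins the chloride pool)
Why: The same buffered mesylate–chloride SN2 exchange avoids the strong acid that would polymerise this labile furylmethyl halide.

Step 7
Reactants: 9 [(6E,10E)-12-chloro-6,10-dimethyldodeca-6,10-dien-1-yn-1-yl]trimethylsilane; 12 3-(chloromethyl)furan
Product: 14 trimethyl[(6E,10E)-13-(furan-3-yl)-6,10-dimethyltrideca-6,10-dien-1-yn-1-yl]silane, via furylmethyl Grignard reagent 13 (not isolated)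
Conditions: 12, Mg, THF, rt; then 9, Li2CuCl4 (cat.), THF, 0 °C
Reagents that add atoms: none
Why: Copper-catalysed Grignard cross-coupling of the 3-furylmethyl reagent with the primary allylic chloride should form C12'–C13' at the CH2 carbon, since attack at the other allylic terminus would create a quaternary centre.

Step 8
Reactants: 14 trimethyl[(6E,10E)-13-(furan-3-yl)-6,10-dimethyltrideca-6,10-dien-1-yn-1-yl]silane
Product: 15 3-[(3E,7E)-4,8-dimethyltrideca-3,7-dien-12-yn-1-yl]furan
Conditions: K2CO3 (cat.), MeOH, rt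
Reagents that add atoms: none
Why: Methanolytic protodesilylation of an alkynylsilane is selective and leaves alkenes and furan unchanged.

Step 9
Reactants: 15 3-[(3E,7E)-4,8-dimethyltrideca-3,7-dien-12-yn-1-yl]furan
Product: 17 (7E,11E)-14-(furan-3-yl)-7,11-dimethyltetradeca-7,11-dien-2-yn-1-ol, via lithium acetylide 16 (not isolated)
Conditions: n-BuLi, THF, −78 °C; (CH2O)n, −78 °C → rt; aq. NH4Cl
Reagents that add atoms: formaldehyde (from paraformaldehyde), C=O
Why: Acetylide hydroxymethylation works because the alkyne C–H is far more acidic than any furan C–H, so one equivalent of base metallates only the alkyne.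

Step 10
Reactants: 17 (7E,11E)-14-(furan-3-yl)-7,11-dimethyltetradeca-7,11-dien-2-yn-1-ol
Product: 18 (2E,7E,11E)-14-(furan-3-yl)-7,11-dimethyltetradeca-2,7,11-trien-1-ol
Conditions: LiAlH4, THF, 0 °C → 45 °C; then H2O
Reagents that add atoms: none
Why: Hydroxyl-directed trans-hydroalumination of a propargylic alcohol gives only the E-allylic alcohol and does not reduce isolated alkenes or the furan.

Step 11
Reactants: 18 (2E,7E,11E)-14-(furan-3-yl)-7,11-dimethyltetradeca-2,7,11-trien-1-ol
Product: 19 {(2R,3R)-3-[(4E,8E)-11-(furan-3-yl)-4,8-dimethylundeca-4,8-dien-1-yl]oxiran-2-yl}methanol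
Conditions: Ti(OiPr)4 (cat.), D-(−)-diethyl tartrate (cat.), t-BuOOH, 4 Å MS, CH2Cl2, −20 °C
Reagents that add atoms: tert-butyl hydroperoxide, CC(C)(C)OO
Why: Sharpless asymmetric epoxidation is directed by the allylic hydroxyl, so only the C2=C3 alkene reacts, and the D-(−)-tartrate ligand should deliver oxygen to the face that gives the (2R,3R) epoxide.

Step 12
Reactants: 19 {(2R,3R)-3-[(4E,8E)-11-(furan-3-yl)-4,8-dimethylundeca-4,8-dien-1-yl]oxiran-2-yl}methanol
Product: 20 (2S,3S,7E,11E)-14-(furan-3-yl)-3,7,11-trimethyltetradeca-7,11-diene-1,2-diol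
Conditions: Me3Al, hexane/CH2Cl2, 0 °C → rt; aq. potassium sodium tartrate
Reagents that add atoms: trimethylaluminium, C[Al](C)C
Why: Me3Al opening of a 2,3-epoxy alcohol through its aluminium alkoxide delivers methyl to C3 by SN2 with inversion, which sets the future C2' as S and leaves C2 (future C1') unchanged.

Step 13
Reactants: 20 (2S,3S,7E,11E)-14-(furan-3-yl)-3,7,11-trimethyltetradeca-7,11-diene-1,2-diol
Product: 21 (2S,3S,7E,11E)-1,2-bis(tert-butyldimethylsilyloxy)-14-(furan-3-yl)-3,7,11-trimethyltetradeca-7,11-diene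
Conditions: TBSOTf, 2,6-lutidine, CH2Cl2, −78 → 0 °C
Reagents that add atoms: tert-butyldimethylsilyl trifluoromethanesulfonate, CC(C)(C)[Si](C)(C)OS(=O)(=O)C(F)(F)F
Why: Silyl triflate with a hindered pyridine base silylates both hydroxyls, including the hindered secondary one, under buffered conditions that spare the furan.

Step 14
Reactants: 21 (2S,3S,7E,11E)-1,2-bis(tert-butyldimethylsilyloxy)-14-(furan-3-yl)-3,7,11-trimethyltetradeca-7,11-diene
Product: 22 (2S,3S,7E,11E)-2-(tert-butyldimethylsilyloxy)-14-(furan-3-yl)-3,7,11-trimethyltetradeca-7,11-dien-1-ol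
Conditions: HF·pyridine, pyridine, THF, 0 °C
Reagents that add atoms: none
Why: Selective desilylation relies on the primary silyl ether being cleaved by buffered HF·pyridine much faster than the secondary one flanked by the C3 branch.

Step 15
Reactants: 22 (2S,3S,7E,11E)-2-(tert-butyldimethylsilyloxy)-14-(furan-3-yl)-3,7,11-trimethyltetradeca-7,11-dien-1-ol
Product: 23 (2S,3S,7E,11E)-2-(tert-butyldimethylsilyloxy)-14-(furan-3-yl)-3,7,11-trimethyltetradeca-7,11-dienal
Conditions: Dess–Martin periodinane, pyridine, CH2Cl2, 0 °C → rt; used crude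
Reagents that add atoms: none
Why: Dess–Martin oxidation under buffered, non-basic conditions gives the α-silyloxy aldehyde without epimerising the α-centre or oxidising the furan.

Step 16
Reactants: 24 methyl propanoate
Product: 26 methyl (2E)-3-(methoxymethoxy)-2-methylprop-2-enoate, via sodium formyl enolate 25 (not isolated)
Conditions: NaH, HCO2Me, THF, 0 °C → rt; then MOMCl, 0 °C → rt; E isomer purified by distillation
Reagents that add atoms: methyl formate, COC=O; chloromethyl methyl ether, COCCl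
Why: Crossed Claisen formylation gives the sodium enolate of the α-formyl ester, and the hard electrophile MOMCl alkylates it on oxygen, the E enol ether (alkoxy trans to the ester, vinylic hydrogen cis to it) being the favoured isomer.

Step 17
Reactants: 26 methyl (2E)-3-(methoxymethoxy)-2-methylprop-2-enoate; 23 (2S,3S,7E,11E)-2-(tert-butyldimethylsilyloxy)-14-(furan-3-yl)-3,7,11-trimethyltetradeca-7,11-dienal
Product: 29 (5S)-5-[(1S,2S,6E,10E)-1-(tert-butyldimethylsilyloxy)-13-(furan-3-yl)-2,6,10-trimethyltrideca-6,10-dien-1-yl]-4-(methoxymethoxy)-3-methylfuran-2(5H)-one, via lithioacrylate 27 (not isolated), via lithium alkoxide adduct 28 (not isolated)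
Conditions: 26, LiN(i-Pr)2, THF, −78 °C; then 23, −78 °C → rt; aq. NH4Cl
Reagents that add atoms: none
Why: LiN(i-Pr)2 removes the vinylic hydrogen of 26 that lies cis to the ester and alpha to the MOM oxygen, giving the ester-chelated, configurationally stable vinyllithium 27, which adds to the aldehyde carbonyl of 23 to form C4–C5; on warming, the lithium alkoxide 28 attacks the methyl ester held cis to it and expels methoxide, forming O1–C2. The closest known reaction type is the addition of β-lithiated β-alkoxyacrylates to aldehydes with spontaneous lactonisation to 4-alkoxybutenolides (tetronates). Ring A closes by 5-exo-trig acyl substitution, made easy because the tetrasubstituted C3=C4 alkene fixes the alkoxide and the ester on the same side. The new C5 stereocentre is set by 1,2-induction from the C1' silyloxy centre: polar Felkin–Anh addition anti to the C–OTBS bond, with a bulky, weakly coordinating silyl ether and a lithium counter-ion in THF, should give the anti (5S,1'S) adduct. The step needs this facial selectivity and needs ring closure to outrun O-to-O silyl migration and epimerisation at C1'; the slowly migrating TBS group, the intramolecular cis ester and the addition of the aldehyde to preformed 27 at −78 °C are what should secure them. The furan and the two trisubstituted alkenes are inert under these conditions.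

Step 18
Reactants: 29 (5S)-5-[(1S,2S,6E,10E)-1-(tert-butyldimethylsilyloxy)-13-(furan-3-yl)-2,6,10-trimethyltrideca-6,10-dien-1-yl]-4-(methoxymethoxy)-3-methylfuran-2(5H)-one
Product: 30 (5S)-5-[(1S,2S,6E,10E)-13-(furan-3-yl)-1-hydroxy-2,6,10-trimethyltrideca-6,10-dien-1-yl]-4-(methoxymethoxy)-3-methylfuran-2(5H)-one
Conditions: HF·pyridine, pyridine, THF, 0 °C → rt
Reagents that add atoms: none
Why: Fluoride desilylation in a weakly acidic medium frees the C1' hydroxyl without the retro-aldol cleavage or C5 epimerisation that a basic fluoride source could cause, and the MOM enol ether should survive.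

Step 19
Reactants: 30 (5S)-5-[(1S,2S,6E,10E)-13-(furan-3-yl)-1-hydroxy-2,6,10-trimethyltrideca-6,10-dien-1-yl]-4-(methoxymethoxy)-3-methylfuran-2(5H)-one
Product: 31 (5E)-5-[(2S,6E,10E)-13-(furan-3-yl)-2,6,10-trimethyltrideca-6,10-dien-1-ylidene]-4-(methoxymethoxy)-3-methylfuran-2(5H)-one
Conditions: PPh3, DEAD, THF, 0 °C → rt
Reagents that add atoms: none
Why: Mitsunobu-type dehydration turns the C1' hydroxyl into an oxyphosphonium leaving group and, with no acidic partner present, the hydrazide base removes the acidic C5–H in an anti-periplanar E2 step, which from the (5S,1'S) isomer can only place C2' cis to C4–O, that is the E alkene, both sp3 stereocentres being consumed.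

Step 20
Reactants: 31 (5E)-5-[(2S,6E,10E)-13-(furan-3-yl)-2,6,10-trimethyltrideca-6,10-dien-1-ylidene]-4-(methoxymethoxy)-3-methylfuran-2(5H)-one
Product: 32 (5E)-5-[(2S,6E,10E)-13-(furan-3-yl)-2,6,10-trimethyltrideca-6,10-dien-1-ylidene]-4-hydroxy-3-methylfuran-2(5H)-one
Conditions: HCl (dilute, in MeOH), MeOH/THF, 0 °C, dark
Reagents that add atoms: none
Why: Acid-catalysed acetal cleavage is unusually easy here because the tetronic acid is a good leaving group, so cold dilute acid should suffice, and methanol traps the methoxymethyl cation before it can attack the furan.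

Step 21
Reactants: 32 (5E)-5-[(2S,6E,10E)-13-(furan-3-yl)-2,6,10-trimethyltrideca-6,10-dien-1-ylidene]-4-hydroxy-3-methylfuran-2(5H)-one
Product: 33 (2E)-2-[(2S,6E,10E)-13-(furan-3-yl)-2,6,10-trimethyltrideca-6,10-dien-1-ylidene]-4-methyl-5-oxo-2,5-dihydrofuran-3-yl hexadecanoate
Conditions: C15H31COCl, Et3N, CH2Cl2, −20 → 0 °C
Reagents that add atoms: hexadecanoyl chloride, CCCCCCCCCCCCCCCC(=O)Cl
Why: O-Acylation of the tetronate anion with an acyl chloride should occur at the C4 oxygen, since C3 is blocked by its methyl group and no nucleophilic catalyst is present to isomerise the E alkene.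

**Compound list**

1 | geranyl acetate | CC(C)=CCC/C(C)=C/COC(C)=O | starting material
2 | (2E,6E)-8-hydroxy-3,7-dimethylocta-2,6-dien-1-yl acetate | CC(=O)OC/C=C(\C)CC/C=C(\C)CO | intermediate
3 | (2E,6E)-8-bromo-3,7-dimethylocta-2,6-dien-1-yl acetate | CC(=O)OC/C=C(\C)CC/C=C(\C)CBr | intermediate
4 | (4-bromobut-1-yn-1-yl)trimethylsilane | C[Si](C)(C)C#CCCBr | starting material
5 | [4-(trimethylsilyl)but-3-yn-1-yl]magnesium bromide | C[Si](C)(C)C#CCC[Mg]Br | intermediate
6 | (2E,6E)-3,7-dimethyl-12-(trimethylsilyl)dodeca-2,6-dien-11-yn-1-yl acetate | CC(=O)OC/C=C(\C)CC/C=C(\C)CCCC#C[Si](C)(C)C | intermediate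
7 | (2E,6E)-3,7-dimethyl-12-(trimethylsilyl)dodeca-2,6-dien-11-yn-1-ol | OC/C=C(\C)CC/C=C(\C)CCCC#C[Si](C)(C)C | intermediate
8 | (2E,6E)-3,7-dimethyl-12-(trimethylsilyl)dodeca-2,6-dien-11-yn-1-yl methanesulfonate | CS(=O)(=O)OC/C=C(\C)CC/C=C(\C)CCCC#C[Si](C)(C)C | intermediate
9 | [(6E,10E)-12-chloro-6,10-dimethyldodeca-6,10-dien-1-yn-1-yl]trimethylsilane | ClC/C=C(\C)CC/C=C(\C)CCCC#C[Si](C)(C)C | intermediate
10 | furan-3-ylmethanol | OCc1ccoc1 | starting material
11 | furan-3-ylmethyl methanesulfonate | CS(=O)(=O)OCc1ccoc1 | intermediate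
12 | 3-(chloromethyl)furan | ClCc1ccoc1 | intermediate
13 | (furan-3-ylmethyl)magnesium chloride | Cl[Mg]Cc1ccoc1 | intermediate
14 | trimethyl[(6E,10E)-13-(furan-3-yl)-6,10-dimethyltrideca-6,10-dien-1-yn-1-yl]silane | C[Si](C)(C)C#CCCC/C(C)=C/CC/C(C)=C/CCc1ccoc1 | intermediate
15 | 3-[(3E,7E)-4,8-dimethyltrideca-3,7-dien-12-yn-1-yl]furan | C#CCCC/C(C)=C/CC/C(C)=C/CCc1ccoc1 | intermediate
16 | lithium acetylide of 15, [(6E,10E)-13-(furan-3-yl)-6,10-dimethyltrideca-6,10-dien-1-yn-1-yl]lithium | [Li]C#CCCC/C(C)=C/CC/C(C)=C/CCc1ccoc1 | intermediate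
17 | (7E,11E)-14-(furan-3-yl)-7,11-dimethyltetradeca-7,11-dien-2-yn-1-ol | OCC#CCCC/C(C)=C/CC/C(C)=C/CCc1ccoc1 | intermediate
18 | (2E,7E,11E)-14-(furan-3-yl)-7,11-dimethyltetradeca-2,7,11-trien-1-ol | OC/C=C/CCC/C(C)=C/CC/C(C)=C/CCc1ccoc1 | intermediate
19 | {(2R,3R)-3-[(4E,8E)-11-(furan-3-yl)-4,8-dimethylundeca-4,8-dien-1-yl]oxiran-2-yl}methanol | OC[C@H]1O[C@@H]1CCC/C(C)=C/CC/C(C)=C/CCc1ccoc1 | intermediate
20 | (2S,3S,7E,11E)-14-(furan-3-yl)-3,7,11-trimethyltetradeca-7,11-diene-1,2-diol | OC[C@@H](O)[C@@H](C)CCC/C(C)=C/CC/C(C)=C/CCc1ccoc1 | intermediate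
21 | (2S,3S,7E,11E)-1,2-bis(tert-butyldimethylsilyloxy)-14-(furan-3-yl)-3,7,11-trimethyltetradeca-7,11-diene | CC(C)(C)[Si](C)(C)OC[C@@H](O[Si](C)(C)C(C)(C)C)[C@@H](C)CCC/C(C)=C/CC/C(C)=C/CCc1ccoc1 | intermediate
22 | (2S,3S,7E,11E)-2-(tert-butyldimethylsilyloxy)-14-(furan-3-yl)-3,7,11-trimethyltetradeca-7,11-dien-1-ol | OC[C@@H](O[Si](C)(C)C(C)(C)C)[C@@H](C)CCC/C(C)=C/CC/C(C)=C/CCc1ccoc1 | intermediate
23 | (2S,3S,7E,11E)-2-(tert-butyldimethylsilyloxy)-14-(furan-3-yl)-3,7,11-trimethyltetradeca-7,11-dienal | O=C[C@@H](O[Si](C)(C)C(C)(C)C)[C@@H](C)CCC/C(C)=C/CC/C(C)=C/CCc1ccoc1 | intermediate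
24 | methyl propanoate | CCC(=O)OC | starting material
25 | sodium 3-methoxy-2-methyl-3-oxoprop-1-en-1-olate | [Na+].[O-]C=C(C)C(=O)OC | intermediate
26 | methyl (2E)-3-(methoxymethoxy)-2-methylprop-2-enoate | COCO/C=C(\C)C(=O)OC | intermediate
27 | methyl (2E)-3-lithio-3-(methoxymethoxy)-2-methylprop-2-enoate | [Li]/C(OCOC)=C(/C)C(=O)OC | intermediate
28 | methyl (2E,4S,5S,6S,10E,14E)-5-(tert-butyldimethylsilyloxy)-17-(furan-3-yl)-4-(lithiooxy)-3-(methoxymethoxy)-2,6,10,14-tetramethylheptadeca-2,10,14-trienoate | COC(=O)/C(C)=C(OCOC)\[C@@H](O[Li])[C@@H](O[Si](C)(C)C(C)(C)C)[C@@H](C)CCC/C(C)=C/CC/C(C)=C/CCc1ccoc1 | intermediate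
29 | (5S)-5-[(1S,2S,6E,10E)-1-(tert-butyldimethylsilyloxy)-13-(furan-3-yl)-2,6,10-trimethyltrideca-6,10-dien-1-yl]-4-(methoxymethoxy)-3-methylfuran-2(5H)-one | COCOC1=C(C)C(=O)O[C@H]1[C@@H](O[Si](C)(C)C(C)(C)C)[C@@H](C)CCC/C(C)=C/CC/C(C)=C/CCc1ccoc1 | intermediate
30 | (5S)-5-[(1S,2S,6E,10E)-13-(furan-3-yl)-1-hydroxy-2,6,10-trimethyltrideca-6,10-dien-1-yl]-4-(methoxymethoxy)-3-methylfuran-2(5H)-one | COCOC1=C(C)C(=O)O[C@H]1[C@@H](O)[C@@H](C)CCC/C(C)=C/CC/C(C)=C/CCc1ccoc1 | intermediate
31 | (5E)-5-[(2S,6E,10E)-13-(furan-3-yl)-2,6,10-trimethyltrideca-6,10-dien-1-ylidene]-4-(methoxymethoxy)-3-methylfuran-2(5H)-one | COCOC1=C(C)C(=O)O/C1=C/[C@@H](C)CCC/C(C)=C/CC/C(C)=C/CCc1ccoc1 | intermediate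
32 | (5E)-5-[(2S,6E,10E)-13-(furan-3-yl)-2,6,10-trimethyltrideca-6,10-dien-1-ylidene]-4-hydroxy-3-methylfuran-2(5H)-one | OC1=C(C)C(=O)O/C1=C/[C@@H](C)CCC/C(C)=C/CC/C(C)=C/CCc1ccoc1 | intermediate
33 | (2E)-2-[(2S,6E,10E)-13-(furan-3-yl)-2,6,10-trimethyltrideca-6,10-dien-1-ylidene]-4-methyl-5-oxo-2,5-dihydrofuran-3-yl hexadecanoate (CNP0269639.1) | CCCCCCCCCCCCCCCC(=O)OC1=C(C)C(=O)O/C1=C/[C@@H](C)CCC/C(C)=C/CC/C(C)=C/CCc1ccoc1 | target

**Step count**

Total: 21 steps. Longest linear sequence: 19 steps (steps 1–5, 7–15 and 17–21, from geranyl acetate 1 to target 33).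

**Steps most likely to fail**

Step 17 (addition–lactonisation). The vinyllithium may decompose before it adds, the addition may show poor facial selectivity at the aldehyde, or silyl transfer to the new alkoxide may outrun ring closure. The fallback sets out from diol 20 and lithioacrylate 27 and comes back at 31; it makes ring A first and then forms C5–C1' by a vinylogous aldol. Diol 20 is cleaved with NaIO4 in THF/H2O to (2S,6E,10E)-13-(furan-3-yl)-2,6,10-trimethyltrideca-6,10-dienal F1. Lithioacrylate 27 is trapped with paraformaldehyde to give, after lactonisation, 4-(methoxymethoxy)-3-methylfuran-2(5H)-one F2. Deprotonation of F2 at C5 with LiN(i-Pr)2 in THF at −78 °C gives lithium 4-(methoxymethoxy)-3-methylfuran-2-olate F3, which should add to F1. The anti adducts, 30 and its isomer (5R)-5-[(1R,2S,6E,10E)-13-(furan-3-yl)-1-hydroxy-2,6,10-trimethyltrideca-6,10-dien-1-yl]-4-(methoxymethoxy)-3-methylfuran-2(5H)-one F4, would be separated from the syn adducts. Both should converge on 31 under the conditions of step 19, because the alkene geometry depends only on the relative configuration at C5 and C1'.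

Step 19 (anti-dehydration). Reversible deprotonation at C5 before the leaving group departs would erase the stereochemical relay and erode the E geometry, and substitution at C1' by the hydrazide may compete. The fallback sets out from 30 and comes back at 31; it replaces phosphonium activation by a discrete sulfonate leaving group and an amine base. Tf2O and pyridine in CH2Cl2 at −78 °C should give (1S,2S,6E,10E)-13-(furan-3-yl)-1-[(2S)-3-(methoxymethoxy)-4-methyl-5-oxo-2,5-dihydrofuran-2-yl]-2,6,10-trimethyltrideca-6,10-dien-1-yl trifluoromethanesulfonate F5. Pyridine is expected to take F5 on by anti E2 as the mixture warms, the far better leaving group leaving no time for a carbanion to equilibrate.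

Step 20 (MOM removal). Acid may isomerise the strained E alkene towards Z or degrade the furan and the dienyl tetronic acid during acetal cleavage. The fallback sets out from 29 and comes back at 33; it changes the order of events so that acid is used before the alkene exists. Cold dilute HCl in MeOH on 29 should remove only the MOM group and give (5S)-5-[(1S,2S,6E,10E)-1-(tert-butyldimethylsilyloxy)-13-(furan-3-yl)-2,6,10-trimethyltrideca-6,10-dien-1-yl]-4-hydroxy-3-methylfuran-2(5H)-one F6. Acylation with C15H31COCl and Et3N gives (2S)-2-[(1S,2S,6E,10E)-1-(tert-butyldimethylsilyloxy)-13-(furan-3-yl)-2,6,10-trimethyltrideca-6,10-dien-1-yl]-4-methyl-5-oxo-2,5-dihydrofuran-3-yl hexadecanoate F7. HF·pyridine then frees the C1' hydroxyl to give (2S)-2-[(1S,2S,6E,10E)-13-(furan-3-yl)-1-hydroxy-2,6,10-trimethyltrideca-6,10-dien-1-yl]-4-methyl-5-oxo-2,5-dihydrofuran-3-yl hexadecanoate F8. Anti-dehydration of F8 with PPh3 and DEAD becomes the last step and should give 33 directly.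

**Further compounds**

F1 | step 17 | (2S,6E,10E)-13-(furan-3-yl)-2,6,10-trimethyltrideca-6,10-dienal | O=C[C@@H](C)CCC/C(C)=C/CC/C(C)=C/CCc1ccoc1
F2 | step 17 | 4-(methoxymethoxy)-3-methylfuran-2(5H)-one | COCOC1=C(C)C(=O)OC1
F3 | step 17 | lithium 4-(methoxymethoxy)-3-methylfuran-2-olate | Cc1c(O[Li])occ1OCOC
F4 | step 17 | (5R)-5-[(1R,2S,6E,10E)-13-(furan-3-yl)-1-hydroxy-2,6,10-trimethyltrideca-6,10-dien-1-yl]-4-(methoxymethoxy)-3-methylfuran-2(5H)-one | COCOC1=C(C)C(=O)O[C@@H]1[C@H](O)[C@@H](C)CCC/C(C)=C/CC/C(C)=C/CCc1ccoc1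
F5 | step 19 | (1S,2S,6E,10E)-13-(furan-3-yl)-1-[(2S)-3-(methoxymethoxy)-4-methyl-5-oxo-2,5-dihydrofuran-2-yl]-2,6,10-trimethyltrideca-6,10-dien-1-yl trifluoromethanesulfonate | COCOC1=C(C)C(=O)O[C@H]1[C@@H](OS(=O)(=O)C(F)(F)F)[C@@H](C)CCC/C(C)=C/CC/C(C)=C/CCc1ccoc1
F6 | step 20 | (5S)-5-[(1S,2S,6E,10E)-1-(tert-butyldimethylsilyloxy)-13-(furan-3-yl)-2,6,10-trimethyltrideca-6,10-dien-1-yl]-4-hydroxy-3-methylfuran-2(5H)-one | OC1=C(C)C(=O)O[C@H]1[C@@H](O[Si](C)(C)C(C)(C)C)[C@@H](C)CCC/C(C)=C/CC/C(C)=C/CCc1ccoc1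
F7 | step 20 | (2S)-2-[(1S,2S,6E,10E)-1-(tert-butyldimethylsilyloxy)-13-(furan-3-yl)-2,6,10-trimethyltrideca-6,10-dien-1-yl]-4-methyl-5-oxo-2,5-dihydrofuran-3-yl hexadecanoate | CCCCCCCCCCCCCCCC(=O)OC1=C(C)C(=O)O[C@H]1[C@@H](O[Si](C)(C)C(C)(C)C)[C@@H](C)CCC/C(C)=C/CC/C(C)=C/CCc1ccoc1
F8 | step 20 | (2S)-2-[(1S,2S,6E,10E)-13-(furan-3-yl)-1-hydroxy-2,6,10-trimethyltrideca-6,10-dien-1-yl]-4-methyl-5-oxo-2,5-dihydrofuran-3-yl hexadecanoate | CCCCCCCCCCCCCCCC(=O)OC1=C(C)C(=O)O[C@H]1[C@@H](O)[C@@H](C)CCC/C(C)=C/CC/C(C)=C/CCc1ccoc1
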